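**Strategy.** The route rests on cutting ring A (C1–C6 of the acetylenic end, carotenoid numbering) across C4–C5 and C6–C1. Its tetrasubstituted C5=C6 double bond, flanked by the C4 methylene and the gem-dimethyl carbon C1, with oxygen at C3 para to C6, is the retron of a Diels–Alder reaction between a 2-silyloxy diene and an alkyne. The key step joins the silyl dienol ether of mesityl oxide (C4–C3–C2–C1) with but-2-ynal (C5, C6, C7) to give the fully substituted cyclohexadiene in one operation. The formyl group becomes the C7≡C8 alkyne; one resolved ring alkyne then feeds both C15 phosphonium salts, which are joined to a C10 dialdehyde by two Wittig reactions.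

Key step: step 2

Remark: carotenoid numbering is used (ring A = acetylenic end, ring B = 7',8'-dihydro end); but-2-ynal, ethyl but-2-ynoate and (2E,4E,6E)-2,7-dimethylocta-2,4,6-trienedial are taken as purchasable, and both hydroxyl groups are carried unprotected through the Wittig steps.

**Step 1**
Reactants: 1 mesityl oxide (4-methylpent-3-en-2-one)
Product: 3 4-methyl-2-(trimethylsilyloxy)penta-1,3-diene, via lithium dienolate 2 (not isolated)
Conditions: LiN(i-Pr)2, THF, −78 °C; then Me3SiCl, −78 °C → rt; non-aqueous work-up, distillation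
Reagents that add atoms: chlorotrimethylsilane, C[Si](C)(C)Cl
Why: Kinetic deprotonation of the enone at its α'-methyl group gives the cross-conjugated lithium dienolate, which is O-silylated to the 2-silyloxy-1,3-diene (silyl enol ether formation).

**Step 2**
Reactants: 3 4-methyl-2-(trimethylsilyloxy)penta-1,3-diene; 4 but-2-ynal
Product: 5 2,6,6-trimethyl-4-(trimethylsilyloxy)cyclohexa-1,4-diene-1-carbaldehyde
Conditions: toluene, BHT (cat.), sealed tube, 110 °C; concentrate and use directly
Reagents that add atoms: none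
Why: The electron-rich 2-silyloxy diene and the acetylenic aldehyde combine in a thermal, concerted but asynchronous [4+2] cycloaddition of normal electron demand. The closest known reaction type is the Diels–Alder reaction of 2-silyloxy-1,3-dienes with acetylenic carbonyl dienophiles, which gives 1-silyloxycyclohexa-1,4-dienes. Ring A is closed in the intermolecular [4+2] mode from the four diene carbons C4–C3–C2–C1 and the two alkyne carbons C5 and C6, so that C4–C5, C6–C1 and the tetrasubstituted C5=C6 bond arise together. No stereocentre is formed, because C3 stays sp2 as the silyl enol ether, so no facial control is required and the C3 configuration is introduced in step 5. The step needs regioselectivity and chemoselectivity: the CH2 terminus of the diene carries the largest HOMO coefficient (2-silyloxy and 4,4-dimethyl donors) and bonds to the β-carbon of the ynal, which places the formyl carbon next to the gem-dimethyl carbon, and the absence of a Lewis acid keeps the C=O group out of hetero-cycloaddition or aldol pathways. The linear dienophile and the late formation of the hindered C6–C1 bond should offset the cis-methyl group that disfavours the s-cis diene.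

**Step 3**
Reactants: 5 2,6,6-trimethyl-4-(trimethylsilyloxy)cyclohexa-1,4-diene-1-carbaldehyde
Product: 7 4-ethynyl-3,5,5-trimethylcyclohex-3-en-1-one, via silyl enol ether enyne 6 (not isolated)
Conditions: Me3SiCHN2, n-BuLi, THF, −78 °C; add 5, −78 °C → rt; then 0.5 M HCl, 0 °C, short contact
Reagents that add atoms: trimethylsilyldiazomethane, C[Si](C)(C)C=[N+]=[N-]
Why: Colvin homologation (addition of the lithiated diazo reagent to the aldehyde, Peterson elimination, loss of N2 and 1,2-hydrogen shift of the alkylidene carbene) should give the terminal alkyne under aprotic conditions that keep the silyl enol ether, and the cold acid quench then frees the C3 ketone without moving the C5=C6 bond.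

**Step 4**
Reactants: 7 4-ethynyl-3,5,5-trimethylcyclohex-3-en-1-one
Product: 8 rac-4-ethynyl-3,5,5-trimethylcyclohex-3-en-1-ol
Conditions: NaBH4, CeCl3·7H2O, MeOH, −40 °C
Reagents that add atoms: none
Why: Luche reduction is fast and nearly neutral at low temperature, so the β,γ-unsaturated ketone should be reduced to the racemic alcohol before it can isomerise into conjugation.

**Step 5**
Reactants: 8 rac-4-ethynyl-3,5,5-trimethylcyclohex-3-en-1-ol
Product: 9 (1R)-4-ethynyl-3,5,5-trimethylcyclohex-3-en-1-yl acetate
Conditions: Burkholderia cepacia lipase (Amano PS, immobilised), vinyl acetate, t-BuOMe, 30 °C, stopped just below half conversion; chromatography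
Reagents that add atoms: vinyl acetate, C=COC(C)=O
Why: Lipase-catalysed kinetic resolution by transesterification should acylate the enantiomer whose bulkier gem-dimethyl side fills the large pocket, i.e. the (R)-alcohol, as with related 3-hydroxy-ionone ring alcohols, so the enzyme sets C3 (and later C3').

**Step 6**
Reactants: 9 (1R)-4-ethynyl-3,5,5-trimethylcyclohex-3-en-1-yl acetate; 10 ethyl but-2-ynoate
Product: 11 ethyl (2E)-5-[(4R)-4-acetoxy-2,6,6-trimethylcyclohex-1-en-1-yl]-3-methylpent-2-en-4-ynoate
Conditions: Pd(OAc)2 (3 mol %), tris(2,6-dimethoxyphenyl)phosphine (3 mol %), benzene, rt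
Reagents that add atoms: none
Why: Palladium-catalysed cross-addition of a terminal alkyne to an ynoate (alkyne–alkyne coupling) delivers the alkynyl group to the β-carbon and hydrogen to the α-carbon in a syn fashion, which should fix the 9E geometry with the alkynyl group trans to the ester.

**Step 7**
Reactants: 11 ethyl (2E)-5-[(4R)-4-acetoxy-2,6,6-trimethylcyclohex-1-en-1-yl]-3-methylpent-2-en-4-ynoate
Product: 12 (2E)-5-[(4R)-4-hydroxy-2,6,6-trimethylcyclohex-1-en-1-yl]-3-methylpent-2-en-4-yn-1-ol
Conditions: i-Bu2AlH (excess), CH2Cl2, −78 → 0 °C; aq. KNaC4H4O6 work-up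
Reagents that add atoms: none
Why: Hydride 1,2-reduction of the conjugated ester gives the allylic alcohol and removes the acetate in the same operation, leaving the enyne and its geometry untouched.

**Step 8**
Reactants: 12 (2E)-5-[(4R)-4-hydroxy-2,6,6-trimethylcyclohex-1-en-1-yl]-3-methylpent-2-en-4-yn-1-ol
Product: 13 [(2E)-5-[(4R)-4-hydroxy-2,6,6-trimethylcyclohex-1-en-1-yl]-3-methylpent-2-en-4-yn-1-yl]triphenylphosphonium bromide
Conditions: PPh3·HBr, MeOH/CH2Cl2, rt, dark
Reagents that add atoms: triphenylphosphine hydrobromide, [Br-].[PH+](c1ccccc1)(c1ccccc1)c1ccccc1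
Why: Only the primary allylic alcohol is activated by HBr and displaced by triphenylphosphine at the primary terminus (phosphonium salt formation), whereas the homoallylic ring alcohol is inert.

**Step 9**
Reactants: 9 (1R)-4-ethynyl-3,5,5-trimethylcyclohex-3-en-1-yl acetate
Product: 14 (1R)-4-ethenyl-3,5,5-trimethylcyclohex-3-en-1-yl acetate
Conditions: H2 (1 atm), Pd/CaCO3–Pb(OAc)2 (Lindlar catalyst), quinoline, hexane/EtOAc, rt, stopped after one equivalent of H2
Reagents that add atoms: none
Why: Lindlar semi-hydrogenation should stop at the vinyl group, and the tetrasubstituted ring olefin does not react.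

**Step 10**
Reactants: 14 (1R)-4-ethenyl-3,5,5-trimethylcyclohex-3-en-1-yl acetate; 10 ethyl but-2-ynoate
Product: 16 ethyl (2E)-5-[(4R)-4-acetoxy-2,6,6-trimethylcyclohex-1-en-1-yl]-3-methylpent-2-enoate, via B-alkyl-9-BBN borane 15 (not isolated)
Conditions: 9-BBN, THF, 0 °C → rt; then 10, CuOAc (5 mol %), P(OPh)3 (10 mol %), KOt-Bu (cat.), t-BuOH, 1,4-dioxane, 40 °C
Reagents that add atoms: none
Why: Anti-Markovnikov hydroboration of the only accessible olefin followed by copper-catalysed conjugate addition of the alkylborane to the ynoate with syn protonation (formal syn-hydroalkylation) should give the 9'E trisubstituted enoate with the new chain trans to the ester.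

**Step 11**
Reactants: 16 ethyl (2E)-5-[(4R)-4-acetoxy-2,6,6-trimethylcyclohex-1-en-1-yl]-3-methylpent-2-enoate
Product: 17 (2E)-5-[(4R)-4-hydroxy-2,6,6-trimethylcyclohex-1-en-1-yl]-3-methylpent-2-en-1-ol
Conditions: i-Bu2AlH (excess), CH2Cl2, −78 → 0 °C; aq. KNaC4H4O6 work-up
Reagents that add atoms: none
Why: Hydride 1,2-reduction of the enoate gives the allylic alcohol with retention of olefin geometry and cleaves the acetate at the same time.

**Step 12**
Reactants: 17 (2E)-5-[(4R)-4-hydroxy-2,6,6-trimethylcyclohex-1-en-1-yl]-3-methylpent-2-en-1-ol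
Product: 18 [(2E)-5-[(4R)-4-hydroxy-2,6,6-trimethylcyclohex-1-en-1-yl]-3-methylpent-2-en-1-yl]triphenylphosphonium bromide
Conditions: PPh3·HBr, MeOH/CH2Cl2, rt
Reagents that add atoms: triphenylphosphine hydrobromide, [Br-].[PH+](c1ccccc1)(c1ccccc1)c1ccccc1
Why: The primary allylic alcohol is converted through its allylic bromide into the phosphonium salt at the primary carbon, which should preserve the E geometry and leave the ring alcohol alone.

**Step 13**
Reactants: 18 [(2E)-5-[(4R)-4-hydroxy-2,6,6-trimethylcyclohex-1-en-1-yl]-3-methylpent-2-en-1-yl]triphenylphosphonium bromide; 19 (2E,4E,6E)-2,7-dimethylocta-2,4,6-trienedial (excess)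
Product: 21 (2E,4E,6E,8E,10E)-13-[(4R)-4-hydroxy-2,6,6-trimethylcyclohex-1-en-1-yl]-2,7,11-trimethyltrideca-2,4,6,8,10-pentaenal, via phosphonium ylide 20 (not isolated)
Conditions: NaOMe, CH2Cl2/MeOH, 0 °C → rt, dark; then heptane, reflux; crystallisation
Reagents that add atoms: none
Why: Wittig olefination of one formyl group of the excess dialdehyde builds C11'=C12', and the hindered Z isomer at the new bond should equilibrate thermally to E.

**Step 14**
Reactants: 21 (2E,4E,6E,8E,10E)-13-[(4R)-4-hydroxy-2,6,6-trimethylcyclohex-1-en-1-yl]-2,7,11-trimethyltrideca-2,4,6,8,10-pentaenal; 13 [(2E)-5-[(4R)-4-hydroxy-2,6,6-trimethylcyclohex-1-en-1-yl]-3-methylpent-2-en-4-yn-1-yl]triphenylphosphonium bromide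
Product: 23 (3R,3'R)-7,8-didehydro-7',8'-dihydro-β,β-carotene-3,3'-diol (all-E), via phosphonium ylide 22 (not isolated)
Conditions: NaOMe, CH2Cl2/MeOH, 0 °C → rt, dark, argon; then EtOAc, 60 °C; chromatography and crystallisation in the dark
Reagents that add atoms: none
Why: Wittig olefination of the C25 aldehyde with the acetylenic C15 ylide closes C11=C12, and mild thermal equilibration without iodine or light should convert the 11Z isomer to E without isomerising the 9E enyne bond.

**Compound list**

1 | mesityl oxide (4-methylpent-3-en-2-one) | CC(=O)C=C(C)C | starting material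
2 | lithium 4-methylpenta-1,3-dien-2-olate (not isolated) | [Li+].[O-]C(=C)C=C(C)C | intermediate
3 | 4-methyl-2-(trimethylsilyloxy)penta-1,3-diene | C=C(O[Si](C)(C)C)C=C(C)C | intermediate
4 | but-2-ynal | CC#CC=O | starting material
5 | 2,6,6-trimethyl-4-(trimethylsilyloxy)cyclohexa-1,4-diene-1-carbaldehyde | CC1=C(C=O)C(C)(C)C=C(O[Si](C)(C)C)C1 | intermediate
6 | 4-ethynyl-3,3,5-trimethyl-1-(trimethylsilyloxy)cyclohexa-1,4-diene (not isolated) | CC1=C(C#C)C(C)(C)C=C(O[Si](C)(C)C)C1 | intermediate
7 | 4-ethynyl-3,5,5-trimethylcyclohex-3-en-1-one | CC1=C(C#C)C(C)(C)CC(=O)C1 | intermediate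
8 | rac-4-ethynyl-3,5,5-trimethylcyclohex-3-en-1-ol | CC1=C(C#C)C(C)(C)CC(O)C1 | intermediate
9 | (1R)-4-ethynyl-3,5,5-trimethylcyclohex-3-en-1-yl acetate | CC1=C(C#C)C(C)(C)C[C@H](OC(C)=O)C1 | intermediate
10 | ethyl but-2-ynoate | CCOC(=O)C#CC | starting material
11 | ethyl (2E)-5-[(4R)-4-acetoxy-2,6,6-trimethylcyclohex-1-en-1-yl]-3-methylpent-2-en-4-ynoate | CC1=C(C#C/C(C)=C/C(=O)OCC)C(C)(C)C[C@H](OC(C)=O)C1 | intermediate
12 | (2E)-5-[(4R)-4-hydroxy-2,6,6-trimethylcyclohex-1-en-1-yl]-3-methylpent-2-en-4-yn-1-ol | CC1=C(C#C/C(C)=C/CO)C(C)(C)C[C@H](O)C1 | intermediate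
13 | [(2E)-5-[(4R)-4-hydroxy-2,6,6-trimethylcyclohex-1-en-1-yl]-3-methylpent-2-en-4-yn-1-yl]triphenylphosphonium bromide | CC1=C(C#C/C(C)=C/C[P+](c2ccccc2)(c2ccccc2)c2ccccc2)C(C)(C)C[C@H](O)C1.[Br-] | intermediate
14 | (1R)-4-ethenyl-3,5,5-trimethylcyclohex-3-en-1-yl acetate | C=CC1=C(C)C[C@@H](OC(C)=O)CC1(C)C | intermediate
15 | (1R)-4-[2-(9-borabicyclo[3.3.1]nonan-9-yl)ethyl]-3,5,5-trimethylcyclohex-3-en-1-yl acetate (not isolated) | B1(CCC2=C(C)C[C@@H](OC(C)=O)CC2(C)C)C3CCCC1CCC3 | intermediate
16 | ethyl (2E)-5-[(4R)-4-acetoxy-2,6,6-trimethylcyclohex-1-en-1-yl]-3-methylpent-2-enoate | CCOC(=O)/C=C(\C)CCC1=C(C)C[C@@H](OC(C)=O)CC1(C)C | intermediate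
17 | (2E)-5-[(4R)-4-hydroxy-2,6,6-trimethylcyclohex-1-en-1-yl]-3-methylpent-2-en-1-ol | OC/C=C(\C)CCC1=C(C)C[C@@H](O)CC1(C)C | intermediate
18 | [(2E)-5-[(4R)-4-hydroxy-2,6,6-trimethylcyclohex-1-en-1-yl]-3-methylpent-2-en-1-yl]triphenylphosphonium bromide | C(/C=C(\C)CCC1=C(C)C[C@@H](O)CC1(C)C)[P+](c2ccccc2)(c2ccccc2)c2ccccc2.[Br-] | intermediate
19 | (2E,4E,6E)-2,7-dimethylocta-2,4,6-trienedial | O=C/C(C)=C/C=C/C=C(C)/C=O | starting material
20 | ylide of 18: (2E)-5-[(4R)-4-hydroxy-2,6,6-trimethylcyclohex-1-en-1-yl]-3-methylpent-2-en-1-ylidene(triphenyl)phosphorane (not isolated) | [CH-](/C=C(\C)CCC1=C(C)C[C@@H](O)CC1(C)C)[P+](c2ccccc2)(c2ccccc2)c2ccccc2 | intermediate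
21 | (2E,4E,6E,8E,10E)-13-[(4R)-4-hydroxy-2,6,6-trimethylcyclohex-1-en-1-yl]-2,7,11-trimethyltrideca-2,4,6,8,10-pentaenal | O=C/C(C)=C/C=C/C=C(C)/C=C/C=C(\C)CCC1=C(C)C[C@@H](O)CC1(C)C | intermediate
22 | ylide of 13: (2E)-5-[(4R)-4-hydroxy-2,6,6-trimethylcyclohex-1-en-1-yl]-3-methylpent-2-en-4-yn-1-ylidene(triphenyl)phosphorane (not isolated) | CC1=C(C#C/C(C)=C/[CH-][P+](c2ccccc2)(c2ccccc2)c2ccccc2)C(C)(C)C[C@H](O)C1 | intermediate
23 | (3R,3'R)-7,8-didehydro-7',8'-dihydro-β,β-carotene-3,3'-diol (all-E) | CC1=C(C#C/C(C)=C/C=C/C(C)=C/C=C/C=C(C)/C=C/C=C(\C)CCC2=C(C)C[C@@H](O)CC2(C)C)C(C)(C)C[C@H](O)C1 | target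

**Totals.** Total step count: 14. Longest linear sequence: 11 steps (1, 2, 3, 4, 5, 9, 10, 11, 12, 13, 14).

**Steps most likely to fail**

Step 2. The cis-methyl group on the dimethyl-substituted diene terminus disfavours the s-cis conformer, so the cycloaddition may be slow enough that thermal oligomerisation of the ynal and loss of the silyl group outrun ring formation. The fallback sets out from diene 3 and replaces the ynal by the thermally robust ynone pent-3-yn-2-one, heated in xylene at 140 °C or promoted by ZnCl2 so that a stepwise Mukaiyama–Michael addition and ring closure form the same two bonds. This should give 1-[2,6,6-trimethyl-4-(trimethylsilyloxy)cyclohexa-1,4-dien-1-yl]ethan-1-one F1. Its methyl ketone is then turned into the alkyne by the enol phosphate route: LiN(i-Pr)2 and ClP(O)(OEt)2 give diethyl 1-[2,6,6-trimethyl-4-(trimethylsilyloxy)cyclohexa-1,4-dien-1-yl]ethenyl phosphate F2, and two further equivalents of LiN(i-Pr)2 eliminate phosphate to give silyl enol ether enyne 6. The cold acid quench brings the sequence back to the route at ketone 7.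

Step 3. Premature loss of the trimethylsilyl group, or deprotonation at the doubly activated C4 methylene by the lithiated diazo reagent, would turn the aldehyde into an unreactive vinylogous enolate before homologation. The fallback sets out from aldehyde 5 and uses a Wittig chloromethylenation with Ph3P=CHCl, generated from (chloromethyl)triphenylphosphonium chloride and NaN(SiMe3)2 in THF at −78 °C. This should give 2-(2-chloroethenyl)-1,3,3-trimethyl-5-(trimethylsilyloxy)cyclohexa-1,4-diene F3 as an E/Z mixture. Dehydrochlorination with LiN(i-Pr)2 (THF, −78 → 0 °C) leads to the acetylide of 6, and the cold acid quench returns to the route at ketone 7.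

Step 10. Slow boron-to-copper transfer of the hindered alkyl group, or isomerisation of the alkenylcopper intermediate before protonation, would lower conversion and erode the E geometry at C9'=C10'. The fallback sets out from borane 15, made from 14 as before, and uses a B-alkyl Suzuki–Miyaura coupling (PdCl2(dppf), aq. K3PO4, THF/DMF, rt) with ethyl (2E)-3-(trifluoromethylsulfonyloxy)but-2-enoate F4. F4 is prepared from ethyl acetoacetate with Tf2O and aqueous Me4NOH in hexanes. The coupling proceeds with retention of the enol triflate geometry and comes back to the route at ester 16.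

**Further compounds**

F1 | step 2 | 1-[2,6,6-trimethyl-4-(trimethylsilyloxy)cyclohexa-1,4-dien-1-yl]ethan-1-one | CC(=O)C1=C(C)CC(O[Si](C)(C)C)=CC1(C)C
F2 | step 2 | diethyl 1-[2,6,6-trimethyl-4-(trimethylsilyloxy)cyclohexa-1,4-dien-1-yl]ethenyl phosphate | C=C(OP(=O)(OCC)OCC)C1=C(C)CC(O[Si](C)(C)C)=CC1(C)C
F3 | step 3 | 2-(2-chloroethenyl)-1,3,3-trimethyl-5-(trimethylsilyloxy)cyclohexa-1,4-diene (E/Z mixture) | ClC=CC1=C(C)CC(O[Si](C)(C)C)=CC1(C)C
F4 | step 10 | ethyl (2E)-3-(trifluoromethylsulfonyloxy)but-2-enoate | CCOC(=O)/C=C(\C)OS(=O)(=O)C(F)(F)F
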